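## The problem

Target 28 is a single cyclohexene ring carrying a cis-fused C5–C6 epoxide, four contiguous stereocentres (C1, C2, C5 and the fully substituted C6) and three acyloxy groups of two kinds: acetate on O1, benzoate on O2 and on the exocyclic O7. With the ring drawn so that O1 points up, O2 is down, the epoxide oxygen is down (syn to O2, anti to O1) and C7 is up. No carbon–carbon bond is difficult. The task is to place five oxygens on seven carbons in the right relative and absolute sense and to tell three hydroxyls apart when they are acylated. The trans C1/C2 diol is the natural source of control: an oxygen on C1 sits next to C6 and can steer a reagent to one face of a π bond at C6, and C6, once set, fixes the epoxide face because the ring must close by backside attack at C5. The vinyl epoxide (C5 is allylic to C3=C4) will not tolerate strong or Lewis acids. A free alkoxide on C1 invites Payne rearrangement and O7→O1 benzoyl transfer, and the esters exclude hydride and strong base late in the route. The feature that opens the key step is that the epoxide oxygen on C6 and the ester oxygen on C7 are vicinal: they are the two oxygens of a dihydroxylated exocyclic C6=C7 alkene flanked by the oxygenated carbons C1 and C5.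

## Retrosynthesis

**Esters last (28 ⇒ 26 ⇒ 25 ⇒ 24).** The O1–acetyl bond, the O2–benzoyl bond and then two O–Si bonds are cut. Acyl groups on O1 and O2 would not survive the enolate and hydride chemistry needed earlier and would migrate between neighbouring hydroxyls, whereas silyl ethers carry through unchanged. The forward sequence must desilylate 24 to diol 25 without generating an alkoxide, acylate the less hindered allylic O2 first with benzoyl chloride 22 to give 26, and acetylate the hindered O1 last with acetic anhydride 27.

**Epoxide C5–O bond (24 ⇒ 23).** Cutting the C5–O bond of the epoxide gives the trans C5,C6-diol 23, in which C5 is epimeric to the target (O5 up, O6 down). The other cut, at C6–O, would demand displacement at a tertiary carbon, and direct epoxidation of a C5=C6 alkene would need both site control within a diene and delivery syn to O2. The forward step must activate only the secondary O5 and let the tertiary O6 displace it with inversion.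

**O7 benzoate (23 ⇒ 21 + 22).** The primary ester is cut to triol 21. O7 has to be capped before the cyclodehydration, otherwise the primary hydroxyl would be activated and a C6–C7 epoxide would form. Selectivity for primary over secondary allylic and tertiary hydroxyl is asked of the forward step.

**The two oxygens on C6 and C7 (21 ⇒ 17).** The C6–O and C7–O bonds are cut together to give the exocyclic alkene of dienol 17. The neighbouring cut, C6–C7, would mean adding a one-carbon nucleophile to a C6 ketone flanked by two oxygenated carbons, which is enolisable, prone to β-elimination and uncertain in facial sense. Precursor 17 has one stereocentre and two oxygens fewer than 21. The forward reaction, osmium-catalysed dihydroxylation with amine oxide 18 and water 19, must attack the exocyclic and not the ring alkene, and from the face opposite O1 and O5.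

**C5 carbinol (17 ⇒ 16).** The C5–H bond is cut to give the cross-conjugated methylene enone 16. The forward reduction must be a 1,2-addition and must deliver hydride anti to the axial silyloxy group on C1, so that O5 ends cis to O1.

**Exocyclic carbon (16 ⇒ 14 ⇒ 11 + 12).** The C6=C7 bond is traced to a C6–C7 single bond made by aminomethylation of the kinetic α'-enolate of enone 11 with iminium salt 12 (Mannich base 14), followed by elimination. Enone 11 lacks C7 and has only the two stereocentres bought from the chiral pool.

**Chiral-pool relay (11 ⇒ 9 ⇒ 8 ⇒ 6 ⇒ 5 ⇒ 4 ⇒ 1).** The trans-4,5-dioxygenated cyclohexenone is traced to (−)-quinic acid 1, whose trans C4/C5 diol becomes C2/C1 of the target with the correct absolute sense. The carboxyl carbon is excised by reduction and glycol cleavage (4 ⇒ 5 ⇒ 6), and the hydroxyl cis to O4 is eliminated to form the enone (6 ⇒ 8). The trans-diol is masked meanwhile as the diacetal from butane-2,3-dione 2 and methanol 3, then exchanged for silyl ethers from chloride 10 (8 ⇒ 9 ⇒ 11).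

## Roads not taken

**Alternative 1:** The cut runs through C1–C6 and C2–C3. Furfuryl benzoate A1 and 2-bromoacrolein A2 would combine in a formyl-exo Diels–Alder reaction under a chiral boron Lewis acid to give 7-oxanorbornene A3.
- Merits: the carbocycle, the quaternary C6 with its oxygen and the CH2OBz arm arise in one catalytic enantioselective step from the achiral materials A1 and A2. No chiral pool is needed, and the first ring is reached far sooner than in the chosen plan.
- Weak points: in A3 the bridge oxygen is bonded to C3, not C5, so an allylic transposition of that oxygen on the same face is still owed. C1 carries Br and CHO where the target has an acyloxy group, and C2 is a bare methylene, so two of the four ring oxygens remain to be introduced by oxidation-state changes. Furan cycloadditions are reversible, and furan A1 must react with its substituted terminus next to the bromine-bearing carbon of A2.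
- Comparison: Alternative 1 is better in convergence and in early step economy. The chosen plan sets against it that every ring oxygen is present from quinic acid 1 or arrives in one dihydroxylation, with no correction of oxidation level at C1 or C2.

**Alternative 2:** The cut is at C2–O and C5–O. 2-(Hydroxymethyl)phenol A4 would be dearomatised to the racemic spiro-epoxy dienone A5, then reduced and O-alkylated to diene A6. Singlet oxygen would add across C2 and C5 anti to the spiro-epoxide oxygen and O1 to give endoperoxide A7. O–O reduction and a Payne rearrangement would then move the epoxide from C6–C7 to C5–C6.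
- Merits: this is probably the shortest route, and phenol A4 is a cheap achiral starting point. O2 and O5 arrive cis in one step, and the Payne shift delivers the epoxide syn to O2 and frees O7. O2 and O7 can then be benzoylated together, which removes the hydroxyl differentiation that the chosen plan must achieve by selective acylation.
- Weak points: A5 is racemic and dimerises readily, so absolute configuration needs a resolution or an asymmetric reduction. The cycloaddition must be anti to two different groups at once, and the later removal of the O1 ether must spare a vinyl epoxide.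
- Comparison: Alternative 2 is better in step count and in ester differentiation. The chosen plan sets against it a secure absolute configuration and the derivation of each new stereocentre from the C1/C2 diol by substrate control, without a dimerisation-prone dienone.

**Alternative 3:** The cut is the C6–O bond, delivered from O2. In dienyl tert-butyl carbonate A8 an iodonium source would activate C5=C6, and the carbonate would attack C6 with loss of its tert-butyl group to give bicyclic iodocarbonate A9 with iodine on C5. Carbonate cleavage would then let O6 displace iodide.
- Merits: the tether guarantees that the epoxide oxygen is syn to O2, which is more secure than the intermolecular face selection of the chosen dihydroxylation. O2 is unmasked while O1 stays silylated, so O1 and O2 are differentiated by construction.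
- Weak points: A8 must itself be made enantiopure with O1 and O2 differentiated and C7 acylated, which costs at least the front end of the chosen plan. An electrophile on a conjugated diene can give 1,4-products, the allylic iodide in A9 is labile, and the conditions that cleave the cyclic carbonate also threaten the C7 benzoate.
- Comparison: Alternative 3 is better in facial certainty and in O1/O2 differentiation. The chosen plan sets against it a simpler precursor and the fact that both new C–O bonds on C6 and C7 are made in one step.

Key step: step 10

Remark on the chemistry: bis-silyl ethers 16 and 17 are assumed to populate the half-chair in which the bulky trans-vicinal silyloxy groups are both axial; the face arguments in steps 9 and 10 rest on this. Locants C1–C7 are those of the target (C1 acetoxy carbon, C2 ring benzoyloxy carbon, C3=C4, C5 epoxide CH, C6 quaternary epoxide carbon, C7 exocyclic CH2). "Up" is the face carrying O1. Compounds 1–11 are also given quinic acid or enone locants where stated.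

## Route

Step 1
Reactants: 1 (−)-quinic acid; 2 butane-2,3-dione; 3 methanol
Product: 4 methyl quinate 4,5-O-butane-2,3-diacetal
Conditions: 2, HC(OMe)3, MeOH, camphorsulfonic acid (cat.), reflux
Reagents that add atoms: butane-2,3-dione CC(=O)C(C)=O; methanol CO
Why: Fischer esterification and butane-2,3-diacetal formation proceed together under acid catalysis; only the trans-diequatorial C4/C5 diol can span the dioxane chair, whose methoxy groups both sit axial (anomeric effect), so the hydroxyl cis to O4 and the tertiary hydroxyl stay free and no ring stereocentre is touched.

Step 2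
Reactants: 4 methyl quinate 4,5-O-butane-2,3-diacetal
Product: 5 1-(hydroxymethyl) triol
Conditions: NaBH4, MeOH, 0 °C → rt
Reagents that add atoms: none
Why: Borohydride reduction of an α-hydroxy ester, which is activated by the neighbouring hydroxyl, gives the primary alcohol; the diacetal is inert to hydride.

Step 3
Reactants: 5 1-(hydroxymethyl) triol
Product: 6 3-hydroxy-4,5-diacetal cyclohexanone
Conditions: NaIO4, SiO2, CH2Cl2/H2O, rt
Reagents that add atoms: none
Why: Periodate glycol cleavage of the only free 1,2-diol (tertiary OH and CH2OH) excises the former carboxyl carbon as formaldehyde and leaves the ketone; the secondary hydroxyl has no free vicinal partner.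

Step 4
Reactants: 6 3-hydroxy-4,5-diacetal cyclohexanone
Product: 8 diacetal-protected (4R,5R)-4,5-dihydroxycyclohex-2-en-1-one, via C3 mesylate 7 (not isolated)
Conditions: MsCl, Et3N, CH2Cl2, 0 °C → rt
Reagents that add atoms: none
Why: Mesylation of the β-hydroxyl and E1cB elimination under the amine base give the conjugated enone; the two acetal-bearing stereocentres are not involved.

Step 5
Reactants: 8 diacetal-protected (4R,5R)-4,5-dihydroxycyclohex-2-en-1-one
Product: 9 (4R,5R)-4,5-dihydroxycyclohex-2-en-1-one
Conditions: CF3CO2H/H2O (20:1), 0 °C → rt; evaporate
Reagents that add atoms: none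
Why: Acid-catalysed hydrolysis of the bis-ketal releases the trans-diol; the enone has no acid-labile bond, and the diol is carried on at once because base would dehydrate it toward hydroquinone.

Step 6
Reactants: 9 (4R,5R)-4,5-dihydroxycyclohex-2-en-1-one; 10 tert-butyldimethylsilyl chloride
Product: 11 (4R,5R)-4,5-bis(tert-butyldimethylsilyloxy)cyclohex-2-en-1-one
Conditions: TBSCl, imidazole, DMAP (cat.), DMF, rt
Reagents that add atoms: tert-butyldimethylsilyl chloride CC(C)(C)[Si](C)(C)Cl
Why: Standard silyl ether formation on both secondary hydroxyls under conditions too weakly basic for β-elimination; the bulky trans-bis-silyl ether later holds the ring in the diaxial half-chair.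

Step 7
Reactants: 11 (4R,5R)-4,5-bis(tert-butyldimethylsilyloxy)cyclohex-2-en-1-one; 12 N,N-dimethylmethyleneiminium iodide
Product: 14 C6-(dimethylaminomethyl) enone (Mannich base), via lithium dienolate 13 (not isolated)
Conditions: LiN(iPr)2, THF, −78 °C; then 12, −78 → −30 °C
Reagents that add atoms: N,N-dimethylmethyleneiminium iodide C[N+](C)=C.[I-]
Why: Kinetic deprotonation occurs at the α'-methylene (C6) and not at the γ-position, and the cross-conjugated lithium dienolate is aminomethylated by the preformed iminium salt (Mannich reaction of a preformed enolate); the low temperature holds back β-elimination of the neighbouring silyloxide, and the configuration at C6 is irrelevant because step 8 erases it.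

Step 8
Reactants: 14 C6-(dimethylaminomethyl) enone (Mannich base)
Product: 16 C6-methylene enone, via trimethylammonium iodide 15 (not isolated)
Conditions: MeI, CH2Cl2, rt; then aq. NaHCO3, CH2Cl2, rt; used directly
Reagents that add atoms: none
Why: Exhaustive N-methylation makes the amine a leaving group and mild base removes the acidic α-proton to expel trimethylamine (Hofmann-type E1cB elimination of a Mannich base methiodide); C1 and C2 are untouched, and the cross-conjugated dienone is reduced without storage.

Step 9
Reactants: 16 C6-methylene enone
Product: 17 dienol with C5-OH cis to O1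
Conditions: NaBH4, CeCl3·7H2O, MeOH, −78 °C
Reagents that add atoms: none
Why: Luche reduction directs hydride to the carbonyl carbon of the dienone (1,2-addition); with both silyloxy groups axial, the C1 silyloxy group shields the upper face 1,3 to the carbonyl, so hydride enters from below and the new C5 hydroxyl ends up, cis to O1.

Step 10
Reactants: 17 dienol with C5-OH cis to O1; 18 N-methylmorpholine N-oxide; 19 water
Product: 21 C5,C6,C7-triol bis-silyl ether, via osmate ester 20 (not isolated)
Conditions: OsO4 (3 mol %), 18 (1.1 equiv), acetone/H2O (5:1), 0 °C → rt; aq. Na2SO3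
Reagents that add atoms: osmium tetroxide O=[Os](=O)(=O)=O (catalytic carrier of both oxygens); N-methylmorpholine N-oxide C[N+]1([O-])CCOCC1; water O
Why: OsO4 adds across the 1,1-disubstituted C6=C7 bond in a concerted suprafacial [3+2] cycloaddition to give the hexavalent-osmium glycolate 20, which 18 re-oxidises and 19 hydrolyses to release 21 and regenerate OsO4 (catalytic dihydroxylation with an amine oxide co-oxidant, a known reaction type applied here to a new diene). No ring of the product is closed; the only ring formed is the transient five-membered osmate ester, closed in the cycloaddition itself. The one new stereocentre, C6, is controlled by the allylic oxygens on C1 and C5: both lie on the upper face with their C–O bonds roughly perpendicular to the alkene plane, so the oxidant approaches from below (osmylation anti to allylic oxygen), placing O6 down and leaving C7 up. Two selectivities are needed. Facial selectivity is secured by this matched pair of allylic substituents, and the free C5 hydroxyl does not direct in aqueous acetone, where hydrogen bonding to the oxidant is swamped. Site selectivity for the exocyclic over the ring alkene rests on three features: the terminal CH2 is the least hindered alkene carbon, the ring alkene is cis-disubstituted, and the ring alkene has an allylic oxygen on each face (O2 below, O5 above) and therefore no open face. The co-oxidant is kept near one equivalent and the reaction is stopped when 17 is consumed, to avoid a second dihydroxylation.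

Step 11
Reactants: 21 C5,C6,C7-triol bis-silyl ether; 22 benzoyl chloride
Product: 23 C7 benzoate C5,C6-diol
Conditions: BzCl (1.05 equiv), pyridine, CH2Cl2, −40 → 0 °C
Reagents that add atoms: benzoyl chloride O=C(Cl)c1ccccc1
Why: Selective esterification: acylation rates fall in the order primary, secondary allylic, tertiary, so one equivalent of acid chloride at low temperature caps O7 only.

Step 12
Reactants: 23 C7 benzoate C5,C6-diol
Product: 24 C5–C6 epoxide bis-silyl ether
Conditions: PPh3, DIAD, THF, 0 °C → rt
Reagents that add atoms: none
Why: Mitsunobu cyclodehydration of a trans-1,2-diol: the secondary O5 forms the alkoxyphosphonium ion and the anti tertiary O6 displaces phosphine oxide intramolecularly (3-exo-tet SN2), inverting C5 and placing the epoxide oxygen down, syn to O2; the tertiary carbinol cannot be activated and the benzoate blocks C7.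

Step 13
Reactants: 24 C5–C6 epoxide bis-silyl ether
Product: 25 epoxy diol
Conditions: HF·pyridine, pyridine, THF, 0 °C → rt
Reagents that add atoms: none
Why: Fluoride cleaves both Si–O bonds under buffered, weakly acidic conditions, so no alkoxide forms on C1 (no Payne rearrangement, no O7→O1 benzoyl shift) and the vinyl epoxide is not ionised.

Step 14
Reactants: 25 epoxy diol; 22 benzoyl chloride
Product: 26 O2,O7-dibenzoate with free C1 hydroxyl
Conditions: BzCl (1.05 equiv), pyridine, CH2Cl2, −40 → −10 °C
Reagents that add atoms: benzoyl chloride O=C(Cl)c1ccccc1
Why: Selective acylation of the less hindered allylic C2 hydroxyl; the C1 hydroxyl is neopentyl-like, flanked by the quaternary epoxide carbon C6 and its CH2OBz arm, and reacts more slowly.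

Step 15
Reactants: 26 O2,O7-dibenzoate with free C1 hydroxyl; 27 acetic anhydride
Product: 28 target: C1 acetate, C2 and C7 benzoates, C5–C6 epoxide
Conditions: Ac2O, pyridine, DMAP (cat.), CH2Cl2, 0 °C → rt
Reagents that add atoms: acetic anhydride CC(=O)OC(C)=O
Why: DMAP-catalysed acetylation (nucleophilic catalysis) esterifies the remaining hindered secondary alcohol under non-acidic conditions that leave the vinyl epoxide and the benzoates intact.

## Compound list

1 | (−)-quinic acid, (1S,3R,4S,5R)-1,3,4,5-tetrahydroxycyclohexane-1-carboxylic acid | O[C@@]1(C(=O)O)C[C@@H](O)[C@@H](O)[C@H](O)C1 | starting material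
2 | butane-2,3-dione | CC(=O)C(C)=O | starting material
3 | methanol | CO | starting material
4 | methyl quinate 4,5-O-butane-2,3-diacetal (methyl ester; trans C4/C5 diol bridged as a (2S,3S)-2,3-dimethoxy-2,3-dimethyl-1,4-dioxane; C1 and C3 hydroxyls free) | COC(=O)[C@]1(O)C[C@@H](O)[C@H]2O[C@](C)(OC)[C@@](C)(OC)O[C@@H]2C1 | intermediate
5 | 1-(hydroxymethyl) triol (ester of 4 reduced to CH2OH) | OC[C@]1(O)C[C@@H](O)[C@H]2O[C@](C)(OC)[C@@](C)(OC)O[C@@H]2C1 | intermediate
6 | 3-hydroxy-4,5-diacetal cyclohexanone (quinic acid locants) | O=C1C[C@@H](O)[C@H]2O[C@](C)(OC)[C@@](C)(OC)O[C@@H]2C1 | intermediate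
7 | C3 mesylate of 6 | O=C1C[C@@H](OS(C)(=O)=O)[C@H]2O[C@](C)(OC)[C@@](C)(OC)O[C@@H]2C1 | intermediate
8 | diacetal-protected (4R,5R)-4,5-dihydroxycyclohex-2-en-1-one | O=C1C=C[C@H]2O[C@](C)(OC)[C@@](C)(OC)O[C@@H]2C1 | intermediate
9 | (4R,5R)-4,5-dihydroxycyclohex-2-en-1-one | O=C1C=C[C@@H](O)[C@H](O)C1 | intermediate
10 | tert-butyldimethylsilyl chloride | CC(C)(C)[Si](C)(C)Cl | starting material
11 | (4R,5R)-4,5-bis(tert-butyldimethylsilyloxy)cyclohex-2-en-1-one (enone C4, C5, C1, C6 are target C2, C1, C5, C6) | O=C1C=C[C@@H](O[Si](C)(C)C(C)(C)C)[C@H](O[Si](C)(C)C(C)(C)C)C1 | intermediate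
12 | N,N-dimethylmethyleneiminium iodide | C[N+](C)=C.[I-] | starting material
13 | lithium dienolate of 11 (O–Li on C5, C5=C6 and C3=C4) | [Li]OC1=C[C@@H](O[Si](C)(C)C(C)(C)C)[C@H](O[Si](C)(C)C(C)(C)C)C=C1 | intermediate
14 | Mannich base: C6-(dimethylaminomethyl) derivative of 11, C6 epimers | CN(C)CC1C(=O)C=C[C@@H](O[Si](C)(C)C(C)(C)C)[C@@H]1O[Si](C)(C)C(C)(C)C | intermediate
15 | trimethylammonium iodide of 14 | C[N+](C)(C)CC1C(=O)C=C[C@@H](O[Si](C)(C)C(C)(C)C)[C@@H]1O[Si](C)(C)C(C)(C)C.[I-] | intermediate
16 | C6-methylene enone: C5 ketone, C3=C4, exocyclic C6=C7, OTBS on C1 (up) and C2 (down) | C=C1C(=O)C=C[C@@H](O[Si](C)(C)C(C)(C)C)[C@@H]1O[Si](C)(C)C(C)(C)C | intermediate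
17 | dienol: 6-methylenecyclohex-3-ene with OH on C5 (up), OTBS on C1 (up) and C2 (down) | C=C1[C@H](O)C=C[C@@H](O[Si](C)(C)C(C)(C)C)[C@@H]1O[Si](C)(C)C(C)(C)C | intermediate
18 | N-methylmorpholine N-oxide | C[N+]1([O-])CCOCC1 | starting material
19 | water | O | starting material
20 | osmate ester: hexavalent-osmium dioxo glycolate bridging O6 (down) and O7 | O=[Os]1(=O)OC[C@]2(O1)[C@H](O)C=C[C@@H](O[Si](C)(C)C(C)(C)C)[C@@H]2O[Si](C)(C)C(C)(C)C | intermediate
21 | triol: C5-OH (up), C6-OH (down), C7-OH; OTBS on C1 (up) and C2 (down) | OC[C@]1(O)[C@H](O)C=C[C@@H](O[Si](C)(C)C(C)(C)C)[C@@H]1O[Si](C)(C)C(C)(C)C | intermediate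
22 | benzoyl chloride | O=C(Cl)c1ccccc1 | starting material
23 | C7 benzoate of 21 (C5-OH up, C6-OH down) | O=C(OC[C@]1(O)[C@H](O)C=C[C@@H](O[Si](C)(C)C(C)(C)C)[C@@H]1O[Si](C)(C)C(C)(C)C)c1ccccc1 | intermediate
24 | C5–C6 epoxide (oxygen down), C7 benzoate, OTBS on C1 (up) and C2 (down) | CC(C)(C)[Si](C)(C)O[C@H]1[C@H](O[Si](C)(C)C(C)(C)C)C=C[C@@H]2O[C@@]21COC(=O)c1ccccc1 | intermediate
25 | epoxy diol: C1-OH (up), C2-OH (down), C7 benzoate | O[C@H]1[C@H](O)C=C[C@@H]2O[C@@]21COC(=O)c1ccccc1 | intermediate
26 | O2,O7-dibenzoate with free C1-OH | O[C@H]1[C@H](OC(=O)c2ccccc2)C=C[C@@H]2O[C@@]21COC(=O)c1ccccc1 | intermediate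
27 | acetic anhydride | CC(=O)OC(C)=O | starting material
28 | target: C1 acetate (up), C2 benzoate (down), C3=C4, C5–C6 epoxide (oxygen down), C7 benzoate | CC(=O)O[C@H]1[C@H](OC(=O)c2ccccc2)C=C[C@@H]2O[C@@]21COC(=O)c1ccccc1 | target

## Step count and least certain steps

Total: 15 steps. Longest linear sequence: 15 steps, from 1 to 28.

**Step 10 (key step).** The ring alkene may be osmylated as well, and facial selectivity may erode, because the pseudoaxial silyloxy group on C2 lies 1,3 to C6 on the lower face and partly offsets the bias from O1 and O5. Fallback, from 17 and returning at 23: the C5 hydroxyl would be silylated (Et3SiCl, imidazole) to the tris-silyl ether F1. Buffered mCPBA would then epoxidise the exocyclic alkene from below to give spiro-epoxide F2; the ring alkene then has a silyloxy group on each face, while the exocyclic alkene has none next to its lower face. PhCO2Cs/PhCO2H in DMF would open F2 at the primary carbon to give the C7 benzoate tertiary alcohol F3. Selective removal of the triethylsilyl group (PPTS, MeOH) would give diol 23. The two C–O bonds are then made in separate steps and the benzoate arrives with the nucleophile, so step 11 is not needed.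

**Step 7.** The lithium dienolate may lose the axial C1 silyloxide, which is aligned with the enolate π system, and the ring would then aromatise; the sparingly soluble iminium salt reacts slowly at the low temperature that prevents this. Fallback, from 11 and returning at 16: soft enolisation (Me3SiOTf, Et3N) would give the trimethylsilyl dienol ether F4. A Mukaiyama aldol reaction with aqueous formaldehyde catalysed by Yb(OTf)3 would give the C6-hydroxymethyl ketone F5. MsCl/Et3N would convert it through the primary mesylate F6 into 16 by E1cB elimination. No strongly basic enolate is involved.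

**Step 9.** Hydride may add 1,4 to the exocyclic enone, the cross-conjugated dienone may dimerise before it is reduced, and facial selectivity at C5 may be incomplete. Fallback, from 14 and returning at 17: the ketone of the Mannich base would be reduced first (NaBH4, CeCl3·7H2O) to the amino alcohol F7, which has no exocyclic enone. N-Oxidation (mCPBA) would give the amine oxide F8, and thermal Cope elimination through the only β-hydrogen, on C6, would unveil the exocyclic alkene of 17. Compounds 15 and 16 are bypassed.

**Step 12.** Activation of the C5 hydroxyl next to a quaternary carbon may be slow, and the allylic oxyphosphonium ion may ionise or be attacked at the far alkene terminus, which would erode the inversion. Fallback, from 23 and returning at 24: selective sulfonylation of the secondary hydroxyl (MsCl, Et3N, −20 °C; the tertiary hydroxyl does not react) would give the C5 mesylate F9, and DBU would close the epoxide by the same anti displacement.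

**Step 14.** Discrimination between O2 and O1 may be incomplete, with over-benzoylation and base-promoted benzoyl migration. Fallback, from 24 and returning at 26: the silyl ethers would be removed one at a time. Controlled HF·pyridine at low temperature would free the less hindered allylic O2 to give the mono-silyl alcohol F10. Benzoylation would give the O2 benzoate O1 silyl ether F11, and a second HF·pyridine treatment would give 26. O1 stays masked until O2 is acylated, and the selective step is a desilylation that can be stopped early and recycled.

## Further compounds

F1 | step 10 | C5 triethylsilyl ether of 17 | C=C1[C@H](O[Si](CC)(CC)CC)C=C[C@@H](O[Si](C)(C)C(C)(C)C)[C@@H]1O[Si](C)(C)C(C)(C)C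
F2 | step 10 | C6–C7 spiro-epoxide (oxygen down at C6) of F1 | C1O[C@]12[C@H](O[Si](CC)(CC)CC)C=C[C@@H](O[Si](C)(C)C(C)(C)C)[C@@H]2O[Si](C)(C)C(C)(C)C
F3 | step 10 | C7 benzoate, C6 tertiary alcohol (down), C5 triethylsilyl ether | O=C(OC[C@]1(O)[C@H](O[Si](CC)(CC)CC)C=C[C@@H](O[Si](C)(C)C(C)(C)C)[C@@H]1O[Si](C)(C)C(C)(C)C)c1ccccc1
F4 | step 7 | trimethylsilyl dienol ether of 11 | C[Si](C)(C)OC1=C[C@@H](O[Si](C)(C)C(C)(C)C)[C@H](O[Si](C)(C)C(C)(C)C)C=C1
F5 | step 7 | C6-hydroxymethyl ketone (C6 epimers) | OCC1C(=O)C=C[C@@H](O[Si](C)(C)C(C)(C)C)[C@@H]1O[Si](C)(C)C(C)(C)C
F6 | step 7 | primary mesylate of F5 | CS(=O)(=O)OCC1C(=O)C=C[C@@H](O[Si](C)(C)C(C)(C)C)[C@@H]1O[Si](C)(C)C(C)(C)C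
F7 | step 9 | amino alcohol: C5-OH (up), C6-CH2NMe2 (C6 epimers) | CN(C)CC1[C@H](O)C=C[C@@H](O[Si](C)(C)C(C)(C)C)[C@@H]1O[Si](C)(C)C(C)(C)C
F8 | step 9 | amine N-oxide of F7 | C[N+](C)([O-])CC1[C@H](O)C=C[C@@H](O[Si](C)(C)C(C)(C)C)[C@@H]1O[Si](C)(C)C(C)(C)C
F9 | step 12 | C5 mesylate of 23 | O=C(OC[C@]1(O)[C@H](OS(C)(=O)=O)C=C[C@@H](O[Si](C)(C)C(C)(C)C)[C@@H]1O[Si](C)(C)C(C)(C)C)c1ccccc1
F10 | step 14 | epoxide with O1 silyl ether and free C2 hydroxyl | CC(C)(C)[Si](C)(C)O[C@H]1[C@H](O)C=C[C@@H]2O[C@@]21COC(=O)c1ccccc1
F11 | step 14 | epoxide with O1 silyl ether and O2 benzoate | CC(C)(C)[Si](C)(C)O[C@H]1[C@H](OC(=O)c2ccccc2)C=C[C@@H]2O[C@@]21COC(=O)c1ccccc1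
A1 | alternative 1 | furfuryl benzoate | O=C(OCc1ccco1)c1ccccc1
A2 | alternative 1 | 2-bromoacrolein | C=C(Br)C=O
A3 | alternative 1 | 7-oxanorbornene bromo-aldehyde | O=C[C@]1(Br)C[C@H]2C=C[C@]1(COC(=O)c1ccccc1)O2
A4 | alternative 2 | 2-(hydroxymethyl)phenol | OCc1ccccc1O
A5 | alternative 2 | racemic 1-oxaspiro[2.5]octa-5,7-dien-4-one | O=C1C=CC=CC12CO2
A6 | alternative 2 | spiro-epoxy cyclohexadiene 4-methoxybenzyl ether | COc1ccc(CO[C@H]2C=CC=C[C@]23CO3)cc1
A7 | alternative 2 | spiro-epoxy endoperoxide | COc1ccc(CO[C@H]2[C@H]3C=C[C@H](OO3)[C@]24CO4)cc1
A8 | alternative 3 | dienyl tert-butyl carbonate | CC(C)(C)OC(=O)O[C@@H]1C=CC=C(COC(=O)c2ccccc2)[C@H]1O[Si](C)(C)C(C)(C)C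
A9 | alternative 3 | bicyclic iodocarbonate | O=C1O[C@@H]2C=C[C@@H](I)[C@](COC(=O)c3ccccc3)(O1)[C@H]2O[Si](C)(C)C(C)(C)C
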